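(Readings and results were computed from invented constants; the scatter is artificial.)

A flask cannot hold more target than the substrate charged, so 100% is the ceiling, and the reckoning is best done on the fraction left. Define the loss exponent L as the natural logarithm of the charge over the target standing at 40 h, product in the second phase counted in, and let c be the substrate charge.

| flask | substrate | reagent in the second phase | remark | time | volume of the second phase over the first |
|---|---|---|---|---|---|
| summer | 16 mM | 3 equiv | run made earlier |  |  |
| spring | 36 mM | 3 equiv | run made earlier |  |  |
| flask | 24 mM | 3.00 equiv |  | 40 h | 2.0 |

| run | time / h | target / % | substrate / % |
|---|---|---|---|
| summer | 3.00 | 57.0 | 36.9 |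
| summer | 8.00 | 73.7 | 0.9 |
| summer | 15.0 | 53.0 | 0.2 |
| summer | 40.0 | 14.9 | 0 |
| spring | 10.0 | 63.9 | 0.2 |
| spring | 20.0 | 37.1 | 0 |
| spring | 30.0 | 21.6 | 0.2 |
| spring | 40.0 | 12.5 | 0 |

(standard deviation of a reading: 0.3 percentage points)

- amounts and yields of target count product in the second phase too
- in the second phase: reagent in the second phase, product in the second phase; everything else is in the first
- charges count per volume of the first phase; a concentration in a rate is the amount of a species over the volume of its own phase; every rate counts per litre of the first phase
- steps under discussion: target <-> isomer of the product; substrate + reagent in the reaction phase -> target; target <-> product in the second phase; reagent in the reaction phase <-> reagent in the second phase; target -> decomposed product; reagent in the reaction phase + target -> over-reaction product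
- the earlier runs hold the two phases in the same ratio of volumes as the flask asked about

- the target and product in the second phase together standing at 40 h, as a percentage of the substrate charged
- part of the substrate charged that has reacted at 40 h

With the main step by itself, substrate + reagent in the reaction phase → target, L is 0. The substrate reads 0% in the summer run and 0% in the spring run at 40.0 h, so my reckoning takes the substrate of the 24 mM flask as fully reacted, with a yield still at the ceiling.

First-order losses multiply the fraction left, so their exponents add. The two late readings give L = 1.90 for the summer run and 2.08 for the spring run. A straight line through them has a slope of 0.00878 mM⁻¹ and an intercept of 1.76.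

Adding the loss that does not grow with c, read as decomposition of target with any early lag folded in, puts L at that intercept and the yield at 17.2%. Adding the part that grows with c, read as a pseudo-first-order over-reaction of target with reagent in the reaction phase, gives the estimated loss exponent of the 24 mM flask, 1.97, and an estimated yield of 13.9%. Two readings of target pay for this estimate.

The forecast stands at 13.9% and 100%: “Interpolating ln(yield) at 40 h between 14.9% and 12.5% gives about 13.9%.”

The flask gives 14.0% and 100%.

    target ⇌ isomer of the product (K = 0.700, k = 0.00330 h⁻¹)
    substrate + reagent in the reaction phase → target (k = 170 M⁻¹ h⁻¹)
    target ⇌ product in the second phase, rate k3*([target] - [product in the second phase]/K3) per volume of the first phase (partition coefficient = 0.460, kL = 0.460 h⁻¹)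
    reagent in the reaction phase ⇌ reagent in the second phase, rate k4*([reagent in the reaction phase] - [reagent in the second phase]/K4) per volume of the first phase (partition coefficient = 1.40, kL = 0.340 h⁻¹)
    target → decomposed product (k = 0.0890 h⁻¹)
    reagent in the reaction phase + target → over-reaction product (k = 1.00 M⁻¹ h⁻¹)

The number does not show the route, and the exponent 1.97 belongs mainly to the conversion of target into decomposed product. The same flask with that step taken away keeps 76.2%, an exponent of 0.272, while decomposed product stands at 75.2% in the flask. Carried beyond its two runs to a neighbouring flask with 96 mM of substrate, the same equivalents and the same time, the line gives L = 2.60, so an estimated yield of 7.41%. That neighbouring flask computes to 8.13%.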